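**Plan**
1. Retrosynthesis: the acetate and the angelate are removed first, then the epoxide (from the C2=C3 alkene, oxygen delivered from a C1 carbinol). The side chain is cut at C7=CH2 (ketone methylenation), C8–O (enolate hydroxylation) and C7–C8 (acyl substitution at a C7 ester). Last, the ring is cut at C4–C5 and C1–C2.
2. Enabling feature: in the six-membered ring, C1(=O)–C2(CH3)–C3(–O) is a masked 2-methylcyclohexane-1,3-dione and O–C6–C5–C7 is a malate (β-hydroxy ester) unit. A malate alkoxide–enolate (C5 nucleophile, C1 ester electrophile) and a 2-siloxyallyl bromide (C4 electrophile, latent C2 enolate) can therefore close the ring in one [3+3] alkylation / silyl shift / Claisen sequence.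
3. Forward order: bromide 5 (3 steps) → ring (step 4) → dione to enone (triflate, reduction) → C1 carbinol → side chain from the C7 ester (ketone, C8–OH, C7=CH2, angelate) → epoxide → C1 ketone → acetate.
4. Stereochemistry: C6 from (S)-malic acid; C5 by anti alkylation of the chelated dianion; the temporary C1 carbinol by axial hydride delivery; the epoxide by hydroxyl-directed epoxidation from that carbinol; C8 by reagent-controlled enolate hydroxylation.
5. Helpers and their removal: O3 (reduced off as its triflate), the C7 ester (becomes the side chain), TBS on O6 (moved there in the key step, exchanged for acetyl at the end), TES and the C1 carbinol (reoxidised).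

Key step: step 4

Atom numbers used below: ring C1 (ketone carbon), C2 (C–CH3), C3 (epoxide CH), C4 (CH2), C5 (CH bearing the side chain), C6 (CH–OAc); side chain C7 (C=CH2) and C8 (CH–O).
Remark: dione 9 is drawn as one enol tautomer; the enol ether geometry in 2–5 has no consequence for the route.

Step 1
Reactants: 1 methyl 2-oxobutanoate
Product: 2 methyl (2Z)-2-[(tert-butyldimethylsilyl)oxy]but-2-enoate
Conditions: TBSOTf, Et3N, CH2Cl2, 0 °C
Reagents that add atoms: tert-butyldimethylsilyl trifluoromethanesulfonate, CC(C)(C)[Si](C)(C)OS(=O)(=O)C(F)(F)F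
Why: Soft enolisation and O-silylation of an α-keto ester can only take place toward C3, so the silyl enol ether should form as a single regioisomer.

Step 2
Reactants: 2 methyl (2Z)-2-[(tert-butyldimethylsilyl)oxy]but-2-enoate
Product: 3 (2Z)-2-[(tert-butyldimethylsilyl)oxy]but-2-en-1-ol
Conditions: i-Bu2AlH (2.2 equiv), CH2Cl2, −78 °C; aq. potassium sodium tartrate (KNaC4H4O6)
Reagents that add atoms: none
Why: 1,2-Reduction of the ester by the aluminium hydride should give the allylic alcohol, the TBS enol ether being stable to hydride and to the neutral tartrate work-up.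

Step 3
Reactants: 3 (2Z)-2-[(tert-butyldimethylsilyl)oxy]but-2-en-1-ol
Product: 5 (2Z)-1-bromo-2-[(tert-butyldimethylsilyl)oxy]but-2-ene, via allylic mesylate 4 (not isolated)
Conditions: MsCl, Et3N, THF, −40 °C; then LiBr, −40 → 0 °C
Reagents that add atoms: lithium bromide, [Li+].[Br-]
Why: Mesylation followed by SN2 displacement with bromide under non-acidic conditions should convert the primary allylic alcohol into the bromide without hydrolysing the enol silane.

Step 4
Reactants: 6 dimethyl (S)-malate; 5 (2Z)-1-bromo-2-[(tert-butyldimethylsilyl)oxy]but-2-ene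
Product: 9 methyl (1R,2S)-2-[(tert-butyldimethylsilyl)oxy]-5-hydroxy-4-methyl-3-oxocyclohex-4-ene-1-carboxylate (enolised 3,5-dione), via lithium alkoxide 7 (not isolated), via ketone enolate 8 (not isolated)
Conditions: LiN(SiMe3)2 (2.2 equiv), THF, −78 → −20 °C; 5, −78 → −10 °C; then DMPU, −10 → 23 °C; aq. HCl (1 M), 0 °C
Reagents that add atoms: none
Why: Proposed new method: The dilithium alkoxide–enolate of 6 is C-alkylated by bromide 5 on the face anti to the C6 alkoxide of the chelated (Z)-enolate (Fráter–Seebach alkylation), which forms C4–C5 and sets C5 by 1,2-induction from the malate stereocentre. On warming with DMPU the C6 alkoxide attacks the silicon of the enol silane through a seven-membered siliconate (O-to-O silyl shift; closest known reactions: base-induced silyl migration between hydroxyls and alkoxide cleavage of silyl enol ethers to regiodefined enolates), which protects O6, removes the charge that deactivates the neighbouring C1 ester and sets the C2=C3 enolate free. The enolate attacks the C1 ester (Claisen/Dieckmann condensation; closest known annulation: the consecutive Michael–Claisen route from 5-oxo esters to cyclohexane-1,3-diones), forming C1–C2, and the methoxide set free deprotonates the dione, which drives the sequence. The ring closes in the 6-(enolendo)-exo-trig mode, whereas closure onto the C7 ester would be 5-(enolendo)-exo-trig and is disfavoured by Baldwin's rules for enolates, so the choice between the two esters is secured by the substrate. C5 is the only new stereocentre (trans to O6), C6 comes unchanged from (S)-malate and C2 is lost in the enolised dione. The step further needs SN2 rather than SN2' attack on 5 and no base able to eliminate the β-silyloxy group after the shift; the primary allylic bromide and the fact that only the enolates are left as bases provide for both.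

Step 5
Reactants: 9 enolised dione
Product: 10 methyl (1R,2S)-2-[(tert-butyldimethylsilyl)oxy]-4-methyl-3-oxo-5-{[(trifluoromethyl)sulfonyl]oxy}cyclohex-4-ene-1-carboxylate
Conditions: Tf2O, Et3N, CH2Cl2, −78 °C
Reagents that add atoms: trifluoromethanesulfonic anhydride, O=S(=O)(OS(=O)(=O)C(F)(F)F)C(F)(F)F
Why: O-Sulfonylation of the 1,3-diketone enolate should take place at the less hindered oxygen on C3, because the C1 oxygen is screened by the neighbouring C6 silyloxy group, giving the 3-triflyloxy enone (enol triflate formation).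

Step 6
Reactants: 10 vinyl triflate
Product: 11 methyl (1R,2S)-2-[(tert-butyldimethylsilyl)oxy]-4-methyl-3-oxocyclohex-4-ene-1-carboxylate
Conditions: Pd(OAc)2 (5 mol %), PPh3, HCO2H, n-Bu3N, DMF, 60 °C
Reagents that add atoms: none
Why: Palladium-catalysed formate reduction of the vinyl triflate (oxidative addition, formate-to-hydride exchange with loss of CO2, reductive elimination) should replace the C3 oxygen by hydrogen and leave the 2-methylcyclohex-2-enone with its carbonyl at C1.

Step 7
Reactants: 11 enone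
Product: 12 methyl (1R,2S,3S)-2-[(tert-butyldimethylsilyl)oxy]-3-hydroxy-4-methylcyclohex-4-ene-1-carboxylate
Conditions: NaBH4, CeCl3·7H2O, MeOH, −78 °C
Reagents that add atoms: none
Why: In this Luche 1,2-reduction the hydride should add axially to the half-chair that carries the C5 ester and the C6 silyloxy group equatorially (the diaxial conformer is screened on both faces), giving the C1 carbinol cis to the C5 substituent and trans to O6, as in the reduction of carvone to cis-carveol.

Step 8
Reactants: 12 allylic alcohol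
Product: 13 methyl (1R,2S,3S)-2-[(tert-butyldimethylsilyl)oxy]-4-methyl-3-[(triethylsilyl)oxy]cyclohex-4-ene-1-carboxylate
Conditions: TESCl, imidazole, DMF, 0 °C
Reagents that add atoms: chlorotriethylsilane, CC[Si](Cl)(CC)CC
Why: Standard silylation masks the C1 carbinol so that O8 will be the only free hydroxyl at the acylation stage, and TES can later be removed in the presence of TBS.

Step 9
Reactants: 13 TES ether ester; 14 5-bromo-2-methylpent-2-ene
Product: 17 1-[(1R,2S,3S)-2-[(tert-butyldimethylsilyl)oxy]-4-methyl-3-[(triethylsilyl)oxy]cyclohex-4-en-1-yl]-5-methylhex-4-en-1-one, via Weinreb amide 15 (not isolated), via Grignard reagent 16 (not isolated)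
Conditions: MeNH(OMe)·HCl (1.5 equiv), i-PrMgCl (3.0 equiv), THF, −20 °C; then 16 (from 14, Mg, THF), −20 → 0 °C; aq. NH4Cl
Reagents that add atoms: none
Why: Aminolysis of the ester by the magnesium amide gives the Weinreb amide, whose chelated tetrahedral adduct with the Grignard reagent should stop at the ketone (Weinreb ketone synthesis), C5 keeping its equatorial and thermodynamically preferred configuration.

Step 10
Reactants: 17 ketone
Product: 18 (2S)-1-[(1R,2S,3S)-2-[(tert-butyldimethylsilyl)oxy]-4-methyl-3-[(triethylsilyl)oxy]cyclohex-4-en-1-yl]-2-hydroxy-5-methylhex-4-en-1-one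
Conditions: KN(SiMe3)2, THF, −78 °C; then (camphorsulfonyl)oxaziridine (one antipode, whichever gives 18), −78 °C; aq. NH4Cl
Reagents that add atoms: (camphorsulfonyl)oxaziridine (stereocentres left unspecified in the SMILES), CC1(C)C2CCC13CS(=O)(=O)N4OC34C2
Why: Kinetic deprotonation at the unhindered C8 methylene gives the Z-enolate, which the enantiopure N-sulfonyloxaziridine should hydroxylate under reagent control (Davis oxidation), the reagent enantiomer being chosen to deliver the (S)-α-hydroxy ketone.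

Step 11
Reactants: 18 α-hydroxy ketone
Product: 19 (3S)-2-[(1S,2S,3S)-2-[(tert-butyldimethylsilyl)oxy]-4-methyl-3-[(triethylsilyl)oxy]cyclohex-4-en-1-yl]-6-methylhepta-1,5-dien-3-ol
Conditions: Zn, CH2Br2, TiCl4, THF/CH2Cl2, 0 → 23 °C
Reagents that add atoms: dibromomethane, BrCBr
Why: The Takai–Lombardo methylenation is non-basic, so the hindered and enolisable α-hydroxy ketone should give the 1,1-disubstituted alkene without epimerisation at C8 or C5 and without β-elimination of the C6 silyloxy group.

Step 12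
Reactants: 19 allylic alcohol; 20 angelic acid
Product: 22 (3S)-2-[(1S,2S,3S)-2-[(tert-butyldimethylsilyl)oxy]-4-methyl-3-[(triethylsilyl)oxy]cyclohex-4-en-1-yl]-6-methylhepta-1,5-dien-3-yl (2Z)-2-methylbut-2-enoate, via mixed anhydride 21 (not isolated)
Conditions: 20, 2,4,6-trichlorobenzoyl chloride, Et3N, toluene, 23 °C; then 19, 80 °C
Reagents that add atoms: none
Why: In this Yamaguchi-type esterification the alcohol should attack the less hindered angeloyl carbonyl of the mixed anhydride, and leaving out a nucleophilic catalyst keeps the Z double bond from isomerising to the tiglate while C8 is untouched.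

Step 13
Reactants: 22 bis-silyl angelate
Product: 23 (3S)-2-[(1S,2S,3S)-2-[(tert-butyldimethylsilyl)oxy]-3-hydroxy-4-methylcyclohex-4-en-1-yl]-6-methylhepta-1,5-dien-3-yl (2Z)-2-methylbut-2-enoate
Conditions: PPTS, MeOH/CH2Cl2, 0 °C
Reagents that add atoms: none
Why: Mild acid methanolysis should cleave the secondary TES ether much faster than the TBS ether (selective silyl ether solvolysis), freeing the C1 allylic alcohol.

Step 14
Reactants: 23 allylic alcohol
Product: 24 (3S)-2-[(1R,2R,3S,4S,6S)-3-[(tert-butyldimethylsilyl)oxy]-2-hydroxy-1-methyl-7-oxabicyclo[4.1.0]heptan-4-yl]-6-methylhepta-1,5-dien-3-yl (2Z)-2-methylbut-2-enoate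
Conditions: VO(acac)2 (5 mol %), t-BuOOH, CH2Cl2, 0 → 23 °C
Reagents that add atoms: tert-butyl hydroperoxide, CC(C)(C)OO
Why: In this hydroxyl-directed epoxidation the vanadium alkoxide of the C1 carbinol should deliver the peroxide oxygen to the C2=C3 bond on its own face, which is the face of the C5 side chain, while the alkenes without a free allylic hydroxyl react much more slowly.

Step 15
Reactants: 24 epoxy alcohol
Product: 25 (3S)-2-[(1S,3S,4S,6S)-3-[(tert-butyldimethylsilyl)oxy]-1-methyl-2-oxo-7-oxabicyclo[4.1.0]heptan-4-yl]-6-methylhepta-1,5-dien-3-yl (2Z)-2-methylbut-2-enoate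
Conditions: Dess–Martin periodinane, CH2Cl2, 0 → 23 °C
Reagents that add atoms: none
Why: Dess–Martin oxidation of the secondary alcohol under near-neutral conditions should give the α,β-epoxy ketone without opening the epoxide or moving the esters.

Step 16
Reactants: 25 epoxy ketone
Product: 26 (3S)-2-[(1S,3S,4S,6S)-3-hydroxy-1-methyl-2-oxo-7-oxabicyclo[4.1.0]heptan-4-yl]-6-methylhepta-1,5-dien-3-yl (2Z)-2-methylbut-2-enoate
Conditions: HF·pyridine, pyridine, THF, 0 → 23 °C
Reagents that add atoms: none
Why: Buffered fluoride cleavage of the TBS ether (desilylation) should free the C6 hydroxyl, the electron-poor epoxy ketone being left intact under buffered conditions.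

Step 17
Reactants: 26 hydroxy epoxy ketone
Product: 27 target, (3S)-2-[(1S,3S,4S,6S)-3-(acetyloxy)-1-methyl-2-oxo-7-oxabicyclo[4.1.0]heptan-4-yl]-6-methylhepta-1,5-dien-3-yl (2Z)-2-methylbut-2-enoate
Conditions: Ac2O, pyridine, DMAP (cat.), CH2Cl2, 0 °C
Reagents that add atoms: acetic anhydride, CC(=O)OC(C)=O
Why: Acylation of the secondary α-hydroxy ketone should give the acetate, C6 keeping its configuration because the equatorial trans arrangement is also the thermodynamically preferred one.

**Compound list**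
1 | methyl 2-oxobutanoate | CCC(=O)C(=O)OC | starting material
2 | methyl (2Z)-2-[(tert-butyldimethylsilyl)oxy]but-2-enoate | C/C=C(\O[Si](C)(C)C(C)(C)C)C(=O)OC | intermediate
3 | (2Z)-2-[(tert-butyldimethylsilyl)oxy]but-2-en-1-ol | C/C=C(\O[Si](C)(C)C(C)(C)C)CO | intermediate
4 | (2Z)-2-[(tert-butyldimethylsilyl)oxy]but-2-en-1-yl methanesulfonate (not isolated) | C/C=C(\O[Si](C)(C)C(C)(C)C)COS(C)(=O)=O | intermediate
5 | (2Z)-1-bromo-2-[(tert-butyldimethylsilyl)oxy]but-2-ene | C/C=C(\O[Si](C)(C)C(C)(C)C)CBr | intermediate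
6 | dimethyl (2S)-2-hydroxybutanedioate, dimethyl (S)-malate | COC(=O)C[C@H](O)C(=O)OC | starting material
7 | dimethyl (2S,3R)-2-hydroxy-3-{(2Z)-2-[(tert-butyldimethylsilyl)oxy]but-2-en-1-yl}butanedioate, present as its lithium alkoxide (not isolated) | COC(=O)[C@@H]([C@H](O)C(=O)OC)C/C(O[Si](C)(C)C(C)(C)C)=C/C | intermediate
8 | dimethyl (2S,3R)-2-[(tert-butyldimethylsilyl)oxy]-3-(2-oxobutyl)butanedioate, present as its C2=C3 lithium enolate (not isolated) | COC(=O)[C@@H]([C@H](O[Si](C)(C)C(C)(C)C)C(=O)OC)CC(=O)CC | intermediate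
9 | methyl (1R,2S)-2-[(tert-butyldimethylsilyl)oxy]-5-hydroxy-4-methyl-3-oxocyclohex-4-ene-1-carboxylate (enol form of the 3,5-dione; ester and silyloxy group trans) | COC(=O)[C@@H]1CC(O)=C(C)C(=O)[C@H]1O[Si](C)(C)C(C)(C)C | intermediate
10 | methyl (1R,2S)-2-[(tert-butyldimethylsilyl)oxy]-4-methyl-3-oxo-5-{[(trifluoromethyl)sulfonyl]oxy}cyclohex-4-ene-1-carboxylate | COC(=O)[C@@H]1CC(OS(=O)(=O)C(F)(F)F)=C(C)C(=O)[C@H]1O[Si](C)(C)C(C)(C)C | intermediate
11 | methyl (1R,2S)-2-[(tert-butyldimethylsilyl)oxy]-4-methyl-3-oxocyclohex-4-ene-1-carboxylate | COC(=O)[C@@H]1CC=C(C)C(=O)[C@H]1O[Si](C)(C)C(C)(C)C | intermediate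
12 | methyl (1R,2S,3S)-2-[(tert-butyldimethylsilyl)oxy]-3-hydroxy-4-methylcyclohex-4-ene-1-carboxylate (hydroxyl cis to the ester, trans to the silyloxy group) | COC(=O)[C@@H]1CC=C(C)[C@H](O)[C@H]1O[Si](C)(C)C(C)(C)C | intermediate
13 | methyl (1R,2S,3S)-2-[(tert-butyldimethylsilyl)oxy]-4-methyl-3-[(triethylsilyl)oxy]cyclohex-4-ene-1-carboxylate | COC(=O)[C@@H]1CC=C(C)[C@H](O[Si](CC)(CC)CC)[C@H]1O[Si](C)(C)C(C)(C)C | intermediate
14 | 5-bromo-2-methylpent-2-ene | CC(C)=CCCBr | starting material
15 | (1R,2S,3S)-2-[(tert-butyldimethylsilyl)oxy]-N-methoxy-N,4-dimethyl-3-[(triethylsilyl)oxy]cyclohex-4-ene-1-carboxamide (not isolated) | CON(C)C(=O)[C@@H]1CC=C(C)[C@H](O[Si](CC)(CC)CC)[C@H]1O[Si](C)(C)C(C)(C)C | intermediate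
16 | (4-methylpent-3-en-1-yl)magnesium bromide (not isolated) | CC(C)=CCC[Mg]Br | intermediate
17 | 1-[(1R,2S,3S)-2-[(tert-butyldimethylsilyl)oxy]-4-methyl-3-[(triethylsilyl)oxy]cyclohex-4-en-1-yl]-5-methylhex-4-en-1-one | CC(C)=CCCC(=O)[C@@H]1CC=C(C)[C@H](O[Si](CC)(CC)CC)[C@H]1O[Si](C)(C)C(C)(C)C | intermediate
18 | (2S)-1-[(1R,2S,3S)-2-[(tert-butyldimethylsilyl)oxy]-4-methyl-3-[(triethylsilyl)oxy]cyclohex-4-en-1-yl]-2-hydroxy-5-methylhex-4-en-1-one | O=C([C@H](CC=C(C)C)O)[C@@H]1CC=C(C)[C@H](O[Si](CC)(CC)CC)[C@H]1O[Si](C)(C)C(C)(C)C | intermediate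
19 | (3S)-2-[(1S,2S,3S)-2-[(tert-butyldimethylsilyl)oxy]-4-methyl-3-[(triethylsilyl)oxy]cyclohex-4-en-1-yl]-6-methylhepta-1,5-dien-3-ol | C=C([C@H](CC=C(C)C)O)[C@@H]1CC=C(C)[C@H](O[Si](CC)(CC)CC)[C@H]1O[Si](C)(C)C(C)(C)C | intermediate
20 | angelic acid, (2Z)-2-methylbut-2-enoic acid | C/C=C(/C)C(=O)O | starting material
21 | (2Z)-2-methylbut-2-enoic 2,4,6-trichlorobenzoic anhydride (not isolated) | C/C=C(/C)C(=O)OC(=O)c1c(Cl)cc(Cl)cc1Cl | intermediate
22 | (3S)-2-[(1S,2S,3S)-2-[(tert-butyldimethylsilyl)oxy]-4-methyl-3-[(triethylsilyl)oxy]cyclohex-4-en-1-yl]-6-methylhepta-1,5-dien-3-yl (2Z)-2-methylbut-2-enoate | C=C([C@H](CC=C(C)C)OC(=O)/C(C)=C\C)[C@@H]1CC=C(C)[C@H](O[Si](CC)(CC)CC)[C@H]1O[Si](C)(C)C(C)(C)C | intermediate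
23 | (3S)-2-[(1S,2S,3S)-2-[(tert-butyldimethylsilyl)oxy]-3-hydroxy-4-methylcyclohex-4-en-1-yl]-6-methylhepta-1,5-dien-3-yl (2Z)-2-methylbut-2-enoate | C=C([C@H](CC=C(C)C)OC(=O)/C(C)=C\C)[C@@H]1CC=C(C)[C@H](O)[C@H]1O[Si](C)(C)C(C)(C)C | intermediate
24 | (3S)-2-[(1R,2R,3S,4S,6S)-3-[(tert-butyldimethylsilyl)oxy]-2-hydroxy-1-methyl-7-oxabicyclo[4.1.0]heptan-4-yl]-6-methylhepta-1,5-dien-3-yl (2Z)-2-methylbut-2-enoate (epoxide and C1 hydroxyl on the face of the side chain, silyloxy group on the other face) | C=C([C@H](CC=C(C)C)OC(=O)/C(C)=C\C)[C@@H]1C[C@@H]2O[C@]2(C)[C@H](O)[C@H]1O[Si](C)(C)C(C)(C)C | intermediate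
25 | (3S)-2-[(1S,3S,4S,6S)-3-[(tert-butyldimethylsilyl)oxy]-1-methyl-2-oxo-7-oxabicyclo[4.1.0]heptan-4-yl]-6-methylhepta-1,5-dien-3-yl (2Z)-2-methylbut-2-enoate | C=C([C@H](CC=C(C)C)OC(=O)/C(C)=C\C)[C@@H]1C[C@@H]2O[C@]2(C)C(=O)[C@H]1O[Si](C)(C)C(C)(C)C | intermediate
26 | (3S)-2-[(1S,3S,4S,6S)-3-hydroxy-1-methyl-2-oxo-7-oxabicyclo[4.1.0]heptan-4-yl]-6-methylhepta-1,5-dien-3-yl (2Z)-2-methylbut-2-enoate | C=C([C@H](CC=C(C)C)OC(=O)/C(C)=C\C)[C@@H]1C[C@@H]2O[C@]2(C)C(=O)[C@H]1O | intermediate
27 | (3S)-2-[(1S,3S,4S,6S)-3-(acetyloxy)-1-methyl-2-oxo-7-oxabicyclo[4.1.0]heptan-4-yl]-6-methylhepta-1,5-dien-3-yl (2Z)-2-methylbut-2-enoate, CNP0150645.2 | C=C([C@H](CC=C(C)C)OC(=O)/C(C)=C\C)[C@@H]1C[C@@H]2O[C@]2(C)C(=O)[C@H]1OC(C)=O | target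

**Totals**
Total step count: 17.
Longest linear sequence: 17 steps (1 → 27 through bromide 5); 14 steps from dimethyl (S)-malate 6.

**Steps most likely to fail**

Step 4 (proposed new method). The O-to-O silyl shift may be slower than intermolecular desilylation by the methoxide set free in the Claisen step, or the unmasked enolate may be protonated before it cyclises, so that ring closure stays incomplete or the silyl group is lost. The fallback uses known reactions in separate steps, sets out from 6 and comes back at 9. Fráter–Seebach alkylation of 6 [LiN(SiMe3)2 (2.2 equiv), THF, −78 → −10 °C] with commercial 1-bromobut-2-yne should give dimethyl (2S,3R)-3-(but-2-yn-1-yl)-2-hydroxybutanedioate F1. Silylation (TBSOTf, 2,6-lutidine, CH2Cl2) gives dimethyl (2S,3R)-3-(but-2-yn-1-yl)-2-[(tert-butyldimethylsilyl)oxy]butanedioate F2. NaAuCl4-catalysed hydration in aqueous ethanol, steered to C3 by 5-exo participation of the C7 ester carbonyl, gives keto diester 8 as an isolated compound. KOt-Bu in THF at 0 °C then effects the Dieckmann condensation to 9.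

Step 10. Enolisation may stray toward C5 with β-elimination of the C6 silanolate, or the facial selectivity at C8 may be poor if reagent and substrate bias are mismatched. The fallback sets C8 by ketone reduction instead of enolate oxidation, sets out from 17 and comes back at 19. Hydroxylation of the potassium enolate with racemic 2-(phenylsulfonyl)-3-phenyloxaziridine gives 1-[(1R,2S,3S)-2-[(tert-butyldimethylsilyl)oxy]-4-methyl-3-[(triethylsilyl)oxy]cyclohex-4-en-1-yl]-2-hydroxy-5-methylhex-4-en-1-one as a mixture of C8 epimers F3. Takai–Lombardo methylenation gives the C8-epimeric 2-[(1S,2S,3S)-2-[(tert-butyldimethylsilyl)oxy]-4-methyl-3-[(triethylsilyl)oxy]cyclohex-4-en-1-yl]-6-methylhepta-1,5-dien-3-ols F4. Dess–Martin oxidation erases C8 and gives 2-[(1S,2S,3S)-2-[(tert-butyldimethylsilyl)oxy]-4-methyl-3-[(triethylsilyl)oxy]cyclohex-4-en-1-yl]-6-methylhepta-1,5-dien-3-one F5. Corey–Bakshi–Shibata reduction with the (R)-Me-CBS oxazaborolidine and catecholborane (toluene, −78 °C), with the branched alkenyl group acting as the large substituent, gives 19.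

Step 7. If the conformer with axial C5 and C6 substituents reacts, hydride adds to the other face of the carbonyl and gives the C1 epimer, which would send the directed epoxidation to the wrong face. The fallback corrects C1 by inversion, sets out from 11 and comes back at 12. The reduction then gives methyl (1R,2S,3R)-2-[(tert-butyldimethylsilyl)oxy]-3-hydroxy-4-methylcyclohex-4-ene-1-carboxylate F6. Mitsunobu reaction (4-nitrobenzoic acid, PPh3, diisopropyl azodicarboxylate, toluene, 0 → 23 °C) inverts C1 and gives methyl (1R,2S,3S)-2-[(tert-butyldimethylsilyl)oxy]-4-methyl-3-[(4-nitrobenzoyl)oxy]cyclohex-4-ene-1-carboxylate F7. Methanolysis (K2CO3, MeOH, 0 °C) gives 12.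

**Further compounds**
F1 | step 4 | dimethyl (2S,3R)-3-(but-2-yn-1-yl)-2-hydroxybutanedioate | COC(=O)[C@@H]([C@H](O)C(=O)OC)CC#CC
F2 | step 4 | dimethyl (2S,3R)-3-(but-2-yn-1-yl)-2-[(tert-butyldimethylsilyl)oxy]butanedioate | COC(=O)[C@@H]([C@H](O[Si](C)(C)C(C)(C)C)C(=O)OC)CC#CC
F3 | step 10 | 1-[(1R,2S,3S)-2-[(tert-butyldimethylsilyl)oxy]-4-methyl-3-[(triethylsilyl)oxy]cyclohex-4-en-1-yl]-2-hydroxy-5-methylhex-4-en-1-one, mixture of C8 epimers | O=C(C(O)CC=C(C)C)[C@@H]1CC=C(C)[C@H](O[Si](CC)(CC)CC)[C@H]1O[Si](C)(C)C(C)(C)C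
F4 | step 10 | 2-[(1S,2S,3S)-2-[(tert-butyldimethylsilyl)oxy]-4-methyl-3-[(triethylsilyl)oxy]cyclohex-4-en-1-yl]-6-methylhepta-1,5-dien-3-ol, mixture of C8 epimers | C=C(C(O)CC=C(C)C)[C@@H]1CC=C(C)[C@H](O[Si](CC)(CC)CC)[C@H]1O[Si](C)(C)C(C)(C)C
F5 | step 10 | 2-[(1S,2S,3S)-2-[(tert-butyldimethylsilyl)oxy]-4-methyl-3-[(triethylsilyl)oxy]cyclohex-4-en-1-yl]-6-methylhepta-1,5-dien-3-one | C=C(C(=O)CC=C(C)C)[C@@H]1CC=C(C)[C@H](O[Si](CC)(CC)CC)[C@H]1O[Si](C)(C)C(C)(C)C
F6 | step 7 | methyl (1R,2S,3R)-2-[(tert-butyldimethylsilyl)oxy]-3-hydroxy-4-methylcyclohex-4-ene-1-carboxylate | COC(=O)[C@@H]1CC=C(C)[C@@H](O)[C@H]1O[Si](C)(C)C(C)(C)C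
F7 | step 7 | methyl (1R,2S,3S)-2-[(tert-butyldimethylsilyl)oxy]-4-methyl-3-[(4-nitrobenzoyl)oxy]cyclohex-4-ene-1-carboxylate | COC(=O)[C@@H]1CC=C(C)[C@H](OC(=O)c2ccc(cc2)[N+](=O)[O-])[C@H]1O[Si](C)(C)C(C)(C)C
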